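**Strategy.** Everything rests on disconnecting the geranyl CH2 from C2' of ring B. C2' is the only ring-B carbon flanked by the C3' oxygen and by C1', the carbon that joins the chromanone. In the key precursor these neighbours are an OMOM group and a bromine, so the C2' hydrogen is the most acidic one. Lithiation, transmetalation to copper and SN2 coupling with geranyl bromide forge the bond in one operation with site control and an untouched E alkene. The bromine then becomes a boronic acid, and a rhodium-catalysed asymmetric 1,4-addition to a 6-prenylchromone attaches ring B to C2 and sets its S configuration. Acid finally removes both MOM groups.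

Key step: step 2

Remark on the chemistry: ring B positions are primed (C1' joins C2 of the chromanone, C2' carries the geranyl group, C3' the hydroxyl, C4' the methoxy group). The ligand antipode named in step 8 is the one expected to give 2S by analogy with related enone additions and would be confirmed on a model chromone first.

**Step 1**
Reactants: 1 5-bromo-2-methoxyphenol
Product: 2 4-bromo-1-methoxy-2-(methoxymethoxy)benzene
Conditions: MOMCl, i-Pr2NEt, CH2Cl2, 0 °C → rt
Reagents that add atoms: chloromethyl methyl ether (MOMCl), COCCl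
Why: Williamson-type O-alkylation of the phenol with the reactive α-chloro ether; the MOM ether then serves as ortho-directing group and is acid-labile at the end.

**Step 2**
Reactants: 2 4-bromo-1-methoxy-2-(methoxymethoxy)benzene; 3 geranyl bromide ((2E)-1-bromo-3,7-dimethylocta-2,6-diene)
Product: 6 1-bromo-2-[(2E)-3,7-dimethylocta-2,6-dien-1-yl]-4-methoxy-3-(methoxymethoxy)benzene, via aryllithium 4 (not isolated), via arylcopper 5 (not isolated)
Conditions: LDA, THF, −78 °C; CuBr·SMe2, −78 → −40 °C; then 3, −78 → 0 °C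
Reagents that add atoms: none
Why: LDA removes the ring hydrogen of 2 that lies between Br and OMOM (the most acidic one through the inductive effect of both groups and lithium coordination by the MOM oxygens) to give 4, and transmetalation to copper gives 5, which is not prone to lose LiBr to an aryne. Arylcopper 5 then displaces bromide at the primary carbon of 3 (overall SN2), forming the bond between C2' of the future ring B and the geranyl CH2. The closest known reaction type is directed ortho-metalation followed by copper-mediated allylation of the aryllithium with prenyl-type halides. No ring is closed and no stereocentre is formed; the 2E alkene of 3 should be carried over because an α-selective displacement never breaks the C2=C3 bond of the geranyl unit. The step needs site selectivity on the arene, secured by the flanking Br/OMOM pair, and α- over γ-attack on the allyl bromide, secured by the γ,γ-disubstitution of 3 and the soft copper nucleophile; the C1' bromine stays as the handle for step 3.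

**Step 3**
Reactants: 6 1-bromo-2-[(2E)-3,7-dimethylocta-2,6-dien-1-yl]-4-methoxy-3-(methoxymethoxy)benzene
Product: 9 {2-[(2E)-3,7-dimethylocta-2,6-dien-1-yl]-4-methoxy-3-(methoxymethoxy)phenyl}boronic acid, via aryllithium 7 (not isolated), via lithium aryltriisopropoxyborate 8 (not isolated)
Conditions: B(Oi-Pr)3, n-BuLi, THF/toluene, −78 °C (in situ quench); then 1 M HCl to pH 5, 0 °C
Reagents that add atoms: triisopropyl borate, CC(C)OB(OC(C)C)OC(C)C; water, O
Why: Bromine–lithium exchange at −78 °C is faster than any deprotonation, and trapping of 7 by the borate (ate complex 8) followed by mild hydrolysis is the standard boronic acid synthesis; the MOM ether and the trisubstituted alkenes are inert.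

**Step 4**
Reactants: 10 5,7-dihydroxy-4H-chromen-4-one
Product: 11 5-hydroxy-7-methoxy-4H-chromen-4-one
Conditions: MeI (1.1 equiv), K2CO3, acetone, reflux
Reagents that add atoms: iodomethane, CI
Why: Selective Williamson methylation: the 7-OH is the more acidic, non-chelated hydroxyl, whereas the 5-OH is tied up in a hydrogen bond to C4=O.

**Step 5**
Reactants: 11 5-hydroxy-7-methoxy-4H-chromen-4-one
Product: 12 5-hydroxy-6-iodo-7-methoxy-4H-chromen-4-one
Conditions: BnMe3N+ ICl2− (1.05 equiv), CaCO3, CH2Cl2/MeOH, rt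
Reagents that add atoms: benzyltrimethylammonium dichloroiodate, C[N+](C)(C)Cc1ccccc1.Cl[I-]Cl
Why: Electrophilic aromatic iodination directed ortho to the free 5-OH by the dichloroiodate reagent, the known way to reach C6 and not C8 in 5-hydroxy-7-alkoxy chromones and flavones.

**Step 6**
Reactants: 12 5-hydroxy-6-iodo-7-methoxy-4H-chromen-4-one; 13 tributyl(3-methylbut-2-en-1-yl)stannane
Product: 14 5-hydroxy-7-methoxy-6-(3-methylbut-2-en-1-yl)-4H-chromen-4-one
Conditions: Pd(PPh3)4 (5 mol %), DMF (degassed), 90 °C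
Reagents that add atoms: none
Why: Stille cross-coupling of an aryl iodide with an allylstannane under neutral conditions that the chromone and the chelated phenol tolerate; reductive elimination at the less hindered allyl terminus should deliver the linear prenyl group.

**Step 7**
Reactants: 14 5-hydroxy-7-methoxy-6-(3-methylbut-2-en-1-yl)-4H-chromen-4-one
Product: 15 7-methoxy-5-(methoxymethoxy)-6-(3-methylbut-2-en-1-yl)-4H-chromen-4-one
Conditions: NaH, MOMCl, DMF, 0 °C → rt
Reagents that add atoms: chloromethyl methyl ether (MOMCl), COCCl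
Why: Deprotonation of the chelated 5-OH and O-alkylation with MOMCl (Williamson type); this removes the acidic phenol before the rhodium step.

**Step 8**
Reactants: 15 7-methoxy-5-(methoxymethoxy)-6-(3-methylbut-2-en-1-yl)-4H-chromen-4-one; 9 {2-[(2E)-3,7-dimethylocta-2,6-dien-1-yl]-4-methoxy-3-(methoxymethoxy)phenyl}boronic acid
Product: 16 (2S)-2-{2-[(2E)-3,7-dimethylocta-2,6-dien-1-yl]-4-methoxy-3-(methoxymethoxy)phenyl}-7-methoxy-5-(methoxymethoxy)-6-(3-methylbut-2-en-1-yl)-2,3-dihydro-4H-chromen-4-one
Conditions: [Rh(OH)((S)-MeO-F12-BIPHEP)]2 (preformed, 3 mol % Rh), 9 (2 equiv), CH2Cl2/H2O, 40 °C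
Reagents that add atoms: none
Why: Rhodium-catalysed asymmetric conjugate (Hayashi–Miyaura) addition of an arylboronic acid to a chromone: the aryl–Rh species inserts the C2=C3 bond, water protonates the oxa-π-allyl rhodium, and the chiral bisphosphine dictates which face of C2 is arylated, setting C2 as S.

**Step 9**
Reactants: 16 the bis-MOM flavanone of step 8
Product: 17 (2S)-2-{2-[(2E)-3,7-dimethylocta-2,6-dien-1-yl]-3-hydroxy-4-methoxyphenyl}-5-hydroxy-7-methoxy-6-(3-methylbut-2-en-1-yl)-2,3-dihydro-4H-chromen-4-one (CNP0241771.1)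
Conditions: 3 M aq. HCl/MeOH (1:9), 45 °C
Reagents that add atoms: none
Why: Acid-catalysed acetal cleavage (MOM removal) of both aryl MOM ethers under mild conditions that should leave the trisubstituted alkenes and the C2 stereocentre untouched.

**Compound list**
1 | 5-bromo-2-methoxyphenol | COc1ccc(Br)cc1O | starting material
2 | 4-bromo-1-methoxy-2-(methoxymethoxy)benzene | COCOc1cc(Br)ccc1OC | intermediate
3 | geranyl bromide, (2E)-1-bromo-3,7-dimethylocta-2,6-diene | BrC/C=C(\C)CCC=C(C)C | starting material
4 | [6-bromo-3-methoxy-2-(methoxymethoxy)phenyl]lithium | [Li]c1c(Br)ccc(OC)c1OCOC | intermediate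
5 | [6-bromo-3-methoxy-2-(methoxymethoxy)phenyl]copper | [Cu]c1c(Br)ccc(OC)c1OCOC | intermediate
6 | 1-bromo-2-[(2E)-3,7-dimethylocta-2,6-dien-1-yl]-4-methoxy-3-(methoxymethoxy)benzene | COCOc1c(OC)ccc(Br)c1C/C=C(\C)CCC=C(C)C | intermediate
7 | {2-[(2E)-3,7-dimethylocta-2,6-dien-1-yl]-4-methoxy-3-(methoxymethoxy)phenyl}lithium | [Li]c1ccc(OC)c(OCOC)c1C/C=C(\C)CCC=C(C)C | intermediate
8 | lithium {2-[(2E)-3,7-dimethylocta-2,6-dien-1-yl]-4-methoxy-3-(methoxymethoxy)phenyl}triisopropoxyborate | CC(C)O[B-](OC(C)C)(OC(C)C)c1ccc(OC)c(OCOC)c1C/C=C(\C)CCC=C(C)C.[Li+] | intermediate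
9 | {2-[(2E)-3,7-dimethylocta-2,6-dien-1-yl]-4-methoxy-3-(methoxymethoxy)phenyl}boronic acid | OB(O)c1ccc(OC)c(OCOC)c1C/C=C(\C)CCC=C(C)C | intermediate
10 | 5,7-dihydroxy-4H-chromen-4-one | O=c1ccoc2cc(O)cc(O)c12 | starting material
11 | 5-hydroxy-7-methoxy-4H-chromen-4-one | O=c1ccoc2cc(OC)cc(O)c12 | intermediate
12 | 5-hydroxy-6-iodo-7-methoxy-4H-chromen-4-one | O=c1ccoc2cc(OC)c(I)c(O)c12 | intermediate
13 | tributyl(3-methylbut-2-en-1-yl)stannane | CCCC[Sn](CCCC)(CCCC)CC=C(C)C | starting material
14 | 5-hydroxy-7-methoxy-6-(3-methylbut-2-en-1-yl)-4H-chromen-4-one | O=c1ccoc2cc(OC)c(CC=C(C)C)c(O)c12 | intermediate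
15 | 7-methoxy-5-(methoxymethoxy)-6-(3-methylbut-2-en-1-yl)-4H-chromen-4-one | O=c1ccoc2cc(OC)c(CC=C(C)C)c(OCOC)c12 | intermediate
16 | (2S)-2-{2-[(2E)-3,7-dimethylocta-2,6-dien-1-yl]-4-methoxy-3-(methoxymethoxy)phenyl}-7-methoxy-5-(methoxymethoxy)-6-(3-methylbut-2-en-1-yl)-2,3-dihydro-4H-chromen-4-one | COCOc1c(OC)ccc([C@@H]2CC(=O)c3c(cc(OC)c(CC=C(C)C)c3OCOC)O2)c1C/C=C(\C)CCC=C(C)C | intermediate
17 | (2S)-2-{2-[(2E)-3,7-dimethylocta-2,6-dien-1-yl]-3-hydroxy-4-methoxyphenyl}-5-hydroxy-7-methoxy-6-(3-methylbut-2-en-1-yl)-2,3-dihydro-4H-chromen-4-one (CNP0241771.1) | COc1ccc([C@@H]2CC(=O)c3c(cc(OC)c(CC=C(C)C)c3O)O2)c(C/C=C(\C)CCC=C(C)C)c1O | target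

**Step count.** Total: 9 steps. Longest linear sequence: 6 steps (steps 4, 5, 6, 7, 8, 9).

**Steps most likely to fail**

Step 8. The ortho-geranyl group may slow transmetalation and insertion, so that protodeboronation of 9 outruns the addition, and the facial selectivity may be eroded. The fallback sets out from 6 and 15 and comes back at 16. Bromine–lithium exchange on 6 (n-BuLi, THF, −78 °C) and quench with DMF should give 2-[(2E)-3,7-dimethylocta-2,6-dien-1-yl]-4-methoxy-3-(methoxymethoxy)benzaldehyde F1. Hot aqueous NaOH/EtOH should open the pyranone of 15 and deformylate it to 1-[2-hydroxy-4-methoxy-6-(methoxymethoxy)-5-(3-methylbut-2-en-1-yl)phenyl]ethan-1-one F2, whose only free phenol is the one next to the ring hydrogen. Claisen–Schmidt condensation of F1 and F2 (KOH, EtOH) should give the chalcone F3, and NaOAc in refluxing EtOH should close it by oxa-Michael addition to the racemic flavanone F4. Kinetic resolution by Noyori transfer hydrogenation (RuCl[(R,R)-TsDPEN](p-cymene), HCO2H/Et3N, the antipode chosen to consume the 2R enantiomer) should reduce that enantiomer to the (2R,4R)-cis-flavan-4-ol F5 and leave (2S)-16, which re-enters at step 9.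

Step 2. The ortho-bromoaryllithium may lose LiBr to an aryne before transmetalation, and part of the allylation may occur at the γ-carbon of geranyl bromide. The fallback sets out from 1 and comes back at 6. Alumina-promoted ortho-allylation of the free phenol 1 with geraniol (acidic alumina, 1,2-dichloroethane, reflux) should attack the only free ortho position and give 3-bromo-2-[(2E)-3,7-dimethylocta-2,6-dien-1-yl]-6-methoxyphenol F6. MOM protection (MOMCl, i-Pr2NEt, CH2Cl2) then gives 6.

Step 5. Iodination may occur at C8 or twice. The fallback sets out from 11 and comes back at 14, bypassing steps 5 and 6. Palladium-catalysed O-tert-allylation of the 5-OH (tert-butyl 2-methylbut-3-en-2-yl carbonate, Pd(PPh3)4, THF) should give 7-methoxy-5-[(2-methylbut-3-en-2-yl)oxy]-4H-chromen-4-one F7. Aromatic Claisen rearrangement (N,N-diethylaniline, 150 °C) should then move the allyl unit, with inversion to a normal prenyl group, to C6, the only free ortho position, and give 14.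

**Further compounds**
F1 | step 8 | 2-[(2E)-3,7-dimethylocta-2,6-dien-1-yl]-4-methoxy-3-(methoxymethoxy)benzaldehyde | COCOc1c(OC)ccc(C=O)c1C/C=C(\C)CCC=C(C)C
F2 | step 8 | 1-[2-hydroxy-4-methoxy-6-(methoxymethoxy)-5-(3-methylbut-2-en-1-yl)phenyl]ethan-1-one | CC(=O)c1c(O)cc(OC)c(CC=C(C)C)c1OCOC
F3 | step 8 | (2E)-3-{2-[(2E)-3,7-dimethylocta-2,6-dien-1-yl]-4-methoxy-3-(methoxymethoxy)phenyl}-1-[2-hydroxy-4-methoxy-6-(methoxymethoxy)-5-(3-methylbut-2-en-1-yl)phenyl]prop-2-en-1-one | COCOc1c(OC)ccc(/C=C/C(=O)c2c(O)cc(OC)c(CC=C(C)C)c2OCOC)c1C/C=C(\C)CCC=C(C)C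
F4 | step 8 | racemic 2-{2-[(2E)-3,7-dimethylocta-2,6-dien-1-yl]-4-methoxy-3-(methoxymethoxy)phenyl}-7-methoxy-5-(methoxymethoxy)-6-(3-methylbut-2-en-1-yl)-2,3-dihydro-4H-chromen-4-one | COCOc1c(OC)ccc(C2CC(=O)c3c(cc(OC)c(CC=C(C)C)c3OCOC)O2)c1C/C=C(\C)CCC=C(C)C
F5 | step 8 | (2R,4R)-2-{2-[(2E)-3,7-dimethylocta-2,6-dien-1-yl]-4-methoxy-3-(methoxymethoxy)phenyl}-7-methoxy-5-(methoxymethoxy)-6-(3-methylbut-2-en-1-yl)-3,4-dihydro-2H-chromen-4-ol | COCOc1c(OC)ccc([C@H]2C[C@@H](O)c3c(cc(OC)c(CC=C(C)C)c3OCOC)O2)c1C/C=C(\C)CCC=C(C)C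
F6 | step 2 | 3-bromo-2-[(2E)-3,7-dimethylocta-2,6-dien-1-yl]-6-methoxyphenol | COc1ccc(Br)c(C/C=C(\C)CCC=C(C)C)c1O
F7 | step 5 | 7-methoxy-5-[(2-methylbut-3-en-2-yl)oxy]-4H-chromen-4-one | O=c1ccoc2cc(OC)cc(OC(C)(C)C=C)c12
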